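**Plan**

1. Numbering (briarane): ten-membered ring C1–C10 with C5=C6; cyclohexene C1, C10, C11–C14; lactone O–C19(=O)–C17–C8–C7; methyls C15 (on C1), C16 (C5), C18 (C17), C20 (C11).
2. Cuts: C5=C6 (ring-closing metathesis), C4–C5 (Grignard), C2–C3 and C8–C9 (two alkoxyallylborations), C10–C11 with C1–C14 (Diels–Alder), C1=C10 (cross-metathesis), and O–C7 with C8–C17 (lactone annulation).
3. Enabling feature: the dihydroxy-γ-lactone ring (O, C19, C17, C8, C7) is an aldol retron at C8–C17 whose ring oxygen sits on C7 next to C6, so a C8 ketone carrying a C6–C7 epoxide can take up a lactic acid enolate and be closed by its acyl oxygen in one operation.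
4. Forward: acrolein → epoxy ketone → lactone (first ring) → enal → cyclohexene (second ring) → C2–C5 chain → ten-membered ring (third ring) → deprotection.
5. Stereochemistry: C9, C2 and C3 from Ipc2B reagents; C7 from Sharpless epoxidation (inverted in the key step); C17 from (R)-lactic acid; C8 by chelation to the C9 ether.
6. C1/C10 from the E-enal geometry and allylic strain at C9; C11/C12 by osmylation anti to the C10 side chain; C4 by chelate-controlled Grignard addition; Z-C5=C6 from the ring closure.

Key step: step 5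

Remark: allyl methoxymethyl ether and (−)-Ipc2BOMe are taken as purchased reagents; C11 (in 18–22) and C12 (in 22) are erased in step 16, so 18–22 are drawn with the expected 11-methyl orientation and 22 without a C12 descriptor.

**Route**

Step 1
Reactants: 1 acrolein
Product: 2 (3R,4R)-4-(methoxymethoxy)hexa-1,5-dien-3-ol
Conditions: allyl methoxymethyl ether, s-BuLi, THF, −78 °C; (−)-Ipc2BOMe; BF3·OEt2; 1, −78 °C; 8-hydroxyquinoline, rt
Reagents that add atoms: [(Z)-3-(methoxymethoxy)allyl]diisopinocampheylborane (formed in the flask), COCO/C=C\CB([C@@H]1C[C@@H]2C[C@H]([C@H]1C)C2(C)C)[C@@H]1C[C@@H]2C[C@H]([C@H]1C)C2(C)C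
Why: Brown (Z)-γ-alkoxyallylboration through a chair transition state gives the syn monoprotected diol, and the isopinocampheyl groups derived from (+)-α-pinene direct the allyl unit to the Si face of the aldehyde, so C8 and C9 are both formed as R.

Step 2
Reactants: 2 (3R,4R)-4-(methoxymethoxy)hexa-1,5-dien-3-ol
Product: 3 epoxy alcohol
Conditions: Ti(OiPr)4 (20 mol%), L-(+)-diisopropyl tartrate (24 mol%), t-BuOOH, 4 Å MS, CH2Cl2, −20 °C
Reagents that add atoms: tert-butyl hydroperoxide, CC(C)(C)OO
Why: Sharpless asymmetric epoxidation touches only the alkene of the free allylic alcohol, and with L-(+)-tartrate the R-configured carbinol C8 is the fast-reacting (matched) antipode, so the erythro epoxide with C7 as R should form.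

Step 3
Reactants: 3 epoxy alcohol
Product: 4 epoxy ketone
Conditions: Dess–Martin periodinane, NaHCO3, CH2Cl2, 0 °C
Reagents that add atoms: none
Why: Dess–Martin oxidation under buffered, near-neutral conditions gives the ketone without opening the epoxide or moving the β,γ-double bond into conjugation, and the product is used at once.

Step 4
Reactants: 5 (R)-lactic acid, 6 pivalaldehyde
Product: 7 (2R,5R)-2-tert-butyl-5-methyl-1,3-dioxolan-4-one
Conditions: TsOH (cat.), H2SO4 (cat.), pentane, reflux, Dean–Stark; crystallisation of the cis isomer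
Reagents that add atoms: none
Why: Acid-catalysed acetalisation (Seebach) under thermodynamic control gives mainly the cis dioxolanone, whose acetal centre stores the configuration of lactic acid for the enolate step.

Step 5
Reactants: 7 (2R,5R)-2-tert-butyl-5-methyl-1,3-dioxolan-4-one, 4 epoxy ketone
Product: 10 lactone triol, via lithium enolate 8 (not isolated), via lithium aldolate 9 (not isolated)
Conditions: LiN(iPr)2, THF, −78 °C; 4 in toluene, −78 °C; BF3·OEt2 (3 equiv), −78 → −20 °C; H2O, then aq. NaHCO3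
Reagents that add atoms: none
Why: Proposed new method: the lithium enolate 8 adds to the doubly α-oxygenated ketone C8 of 4 (aldol, C8–C17), and once BF3 activates the epoxide of aldolate 9 the acylal carbonyl oxygen opens it at C7 with inversion (O–C7), after which the dioxolanylium ion sheds its tert-butyl acetal carbon as an oxocarbenium ion that water turns into pivalaldehyde and the free C17 hydroxyl, so the sequence amounts to a formal [3+2] lactone annulation. The closest known reactions are Seebach's aldol additions of lactic acid dioxolanone enolates to ketones and the Lewis-acid lactonisation of γ,δ-epoxy esters with loss of the ester alkyl group. The lactone ring closes 5-exo-tet on the terminal epoxide. C17 is fixed by the tert-butyl group (the ketone meets the enolate face anti to it, net replacement of H by C8 with retention), C8 by a lithium chelate between the ketone and the C9 MOM ether that is attacked anti to the vinyl group, and C7 by inversion of the epoxide centre set in step 2. The step needs 1,2-addition to outrun proton transfer from C9–H and needs the acylal oxygen to outrun the C8 alkoxide at the epoxide; the low temperature, the strongly electrophilic ketone, the binding of the alkoxide by boron and the 5-exo geometry (the alkoxide could only close a three- or four-membered ring) are expected to secure this.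

Step 6
Reactants: 10 lactone triol
Product: 11 tris(triethylsilyl) ether
Conditions: Et3SiOTf (4 equiv), 2,6-lutidine, CH2Cl2, −78 → 0 °C
Reagents that add atoms: triethylsilyl triflate, CC[Si](CC)(CC)OS(=O)(=O)C(F)(F)F
Why: Silylation with the silyl triflate is strong enough to cap the primary and both hindered tertiary hydroxyls, which later prevents retro-aldol opening of the β-hydroxy lactone under basic conditions.

Step 7
Reactants: 11 tris(triethylsilyl) ether
Product: 12 C9 alcohol
Conditions: Me2BBr, CH2Cl2, −78 °C; THF/aq. NaHCO3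
Reagents that add atoms: none
Why: Bromodimethylborane (Guindon acetal cleavage) removes the MOM group at −78 °C through its oxocarbenium ion and leaves the silyl ethers and the lactone intact, so only the C9 hydroxyl is freed.

Step 8
Reactants: 12 C9 alcohol
Product: 13 C9 acetate
Conditions: Ac2O, DMAP, pyridine, rt
Reagents that add atoms: acetic anhydride, CC(=O)OC(C)=O
Why: DMAP-catalysed acetylation of the only free hydroxyl installs the C9 acetate of the target.

Step 9
Reactants: 13 C9 acetate, 14 methacrolein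
Product: 15 (E)-enal
Conditions: second-generation Hoveyda–Grubbs catalyst RuCl2(H2IMes)(=CH-C6H4-2-OiPr) (10 mol%), 14 (10 equiv), CH2Cl2, 40 °C
Reagents that add atoms: none
Why: Olefin cross-metathesis of the terminal alkene with excess methacrolein should give the (E)-2-methyl enal under thermodynamic control with loss of ethylene, the allylic acetate and silyl ethers being inert to the ruthenium carbene.

Step 10
Reactants: 16 ethyl vinyl ketone
Product: 17 (Z)-3-(tert-butyldimethylsilyloxy)penta-1,3-diene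
Conditions: t-BuMe2SiOTf, Et3N, Et2O, 0 °C
Reagents that add atoms: tert-butyldimethylsilyl triflate, CC(C)(C)[Si](C)(C)OS(=O)(=O)C(F)(F)F
Why: Soft enolisation and O-silylation of the ethyl ketone gives the (Z)-silyl dienol ether, in which the terminal methyl group points away from the s-cis diene.

Step 11
Reactants: 15 (E)-enal, 17 (Z)-3-(tert-butyldimethylsilyloxy)penta-1,3-diene
Product: 18 cyclohexene aldehyde
Conditions: Me2AlCl (2.5 equiv), CH2Cl2, −78 → −30 °C; aq. Rochelle salt
Reagents that add atoms: none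
Why: Lewis-acid-promoted Diels–Alder reaction: the siloxy group sends the nucleophilic diene terminus C11 to the β-carbon C10, the E-geometry of the enal places C2 and C9 trans on the new ring, and because 1,3-allylic strain holds C9–H in the plane of the alkene the diene should add to the face opposite the fully substituted C8, which gives C1 and C10 as in the target.

Step 12
Reactants: 18 cyclohexene aldehyde
Product: 19 enone aldehyde
Conditions: Pd(OAc)2 (1.1 equiv), MeCN, 40 °C
Reagents that add atoms: none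
Why: Saegusa–Ito dehydrogenation of the regiodefined silyl enol ether gives the C13=C14 enone, since the palladium enolate can lose a β-hydrogen only from C14.

Step 13
Reactants: 19 enone aldehyde
Product: 20 C2 alcohol
Conditions: allyl methoxymethyl ether, s-BuLi, THF, −78 °C; (−)-Ipc2BOMe; BF3·OEt2; 19, −78 °C; 8-hydroxyquinoline, rt
Reagents that add atoms: [(Z)-3-(methoxymethoxy)allyl]diisopinocampheylborane (formed in the flask), COCO/C=C\CB([C@@H]1C[C@@H]2C[C@H]([C@H]1C)C2(C)C)[C@@H]1C[C@@H]2C[C@H]([C@H]1C)C2(C)C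
Why: A second Brown (Z)-γ-alkoxyallylboration, selective for the aldehyde over the enone, adds to the Si face of the neopentyl aldehyde under reagent control and gives the syn C2 alcohol (R) and C3 MOM ether (R), with the vinyl group as masked C4.

Step 14
Reactants: 20 C2 alcohol
Product: 21 C2 acetate
Conditions: Ac2O, DMAP, pyridine, 40 °C
Reagents that add atoms: acetic anhydride, CC(=O)OC(C)=O
Why: DMAP-catalysed acetylation of the only free hydroxyl installs the C2 acetate of the target.

Step 15
Reactants: 21 C2 acetate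
Product: 22 allylic alcohol
Conditions: NaBH4, CeCl3·7H2O, MeOH, −78 °C
Reagents that add atoms: none
Why: Luche reduction gives the allylic alcohol by 1,2-attack on the enone and at −78 °C leaves the esters and the lactone alone; both C12 epimers serve in step 16.

Step 16
Reactants: 22 allylic alcohol
Product: 23 cyclohexadiene
Conditions: Burgess reagent (methyl N-(triethylammoniosulfonyl)carbamate), benzene, 50 °C
Reagents that add atoms: none
Why: Burgess dehydration of the allylic alcohol can remove only H-11 because C1 is quaternary, so the conjugated C11=C12–C13=C14 diene should result by either a syn or an ionic elimination.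

Step 17
Reactants: 23 cyclohexadiene
Product: 24 11,12-diol
Conditions: OsO4 (2 mol%), N-methylmorpholine N-oxide (1.05 equiv), acetone/H2O, 0 °C
Reagents that add atoms: N-methylmorpholine N-oxide, C[N+]1([O-])CCOCC1; water, O
Why: Upjohn dihydroxylation should take the electron-rich trisubstituted C11=C12 bond of the diene in preference to C13=C14 (next to quaternary C1) and to the terminal vinyl group (deactivated by the allylic oxygen), from the α face anti to the C10 side chain and the C1 methyl group, which gives the cis (11S,12R)-diol.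

Step 18
Reactants: 24 11,12-diol
Product: 25 acetonide
Conditions: 2-methoxypropene, PPTS (cat.), CH2Cl2, 0 °C
Reagents that add atoms: 2-methoxypropene, COC(C)=C
Why: Acid-catalysed ketalisation of the cis diol protects it against periodate, the Grignard reagent and the acylation that follow.

Step 19
Reactants: 25 acetonide
Product: 27 C4 aldehyde, via vicinal diol 26 (not isolated)
Conditions: OsO4 (4 mol%), NaIO4 (4 equiv), 2,6-lutidine, dioxane/H2O, rt
Reagents that add atoms: sodium periodate, [Na+].[O-]I(=O)(=O)=O; water, O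
Why: Lemieux–Johnson oxidation cleaves the unhindered terminal alkene to the C4 aldehyde, while the ring alkene, flanked by quaternary C1 and the ketal oxygen, is osmylated far more slowly.

Step 20
Reactants: 27 C4 aldehyde
Product: 28 C4 alcohol
Conditions: CH2=C(CH3)MgBr (1.5 equiv), CH2Cl2/THF, −78 °C; aq. NH4Cl at −78 °C
Reagents that add atoms: isopropenylmagnesium bromide, CC(=C)[Mg]Br
Why: Cram-chelate addition of the Grignard reagent to the α-MOM-oxy aldehyde (magnesium bridging the aldehyde and the C3 oxygen, attack past H-3) gives the 3,4-syn alcohol, C4 as S, and at −78 °C the aldehyde reacts well ahead of the esters and the lactone.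

Step 21
Reactants: 28 C4 alcohol
Product: 29 C4 hexanoate
Conditions: hexanoyl chloride, pyridine, DMAP (cat.), CH2Cl2, 0 °C
Reagents that add atoms: hexanoyl chloride, CCCCCC(=O)Cl
Why: Acylation of the only free hydroxyl installs the hexanoate of the target.

Step 22
Reactants: 29 C4 hexanoate
Product: 30 C6 aldehyde
Conditions: (COCl)2, DMSO, CH2Cl2, −78 → −30 °C; Et3N
Reagents that add atoms: none
Why: Under Swern conditions a primary triethylsilyl ether is cleaved by the chlorosulfonium salt and oxidised to the aldehyde in one operation, while the tertiary silyl ethers cannot react.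

Step 23
Reactants: 30 C6 aldehyde
Product: 31 metathesis diene
Conditions: Ph3PCH3Br, KN(SiMe3)2, THF, 0 °C; 30, −78 → 0 °C
Reagents that add atoms: methylenetriphenylphosphorane (formed in the flask), C=P(c1ccccc1)(c1ccccc1)c1ccccc1
Why: Wittig methylenation with the salt-free ylide at low temperature converts the aldehyde into the C7 vinyl group faster than the ylide attacks the esters or epimerises C7.

Step 24
Reactants: 31 metathesis diene
Product: 32 protected macrocycle
Conditions: second-generation Hoveyda–Grubbs catalyst RuCl2(H2IMes)(=CH-C6H4-2-OiPr) (15 mol%), toluene (1 mM), 80 °C, argon sparge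
Reagents that add atoms: none
Why: Ring-closing metathesis joins the C7 vinyl and C5 isopropenyl groups into the ten-membered ring, and the trans-fused lactone and cyclohexene are expected to hold the two alkenes close and to make the Z trisubstituted C5=C6 alkene the less strained product.

Step 25
Reactants: 32 protected macrocycle
Product: 33 bis(silyl ether) of the target
Conditions: Me2BBr, CH2Cl2, −78 °C; THF/aq. NaHCO3
Reagents that add atoms: none
Why: Bromodimethylborane cleaves acetals at the acetal carbon, so the C3 MOM ether and the 11,12-acetonide are removed without ionising the allylic C12–O and C4–O bonds or touching the esters.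

Step 26
Reactants: 33 bis(silyl ether) of the target
Product: 34 CNP0153048.1
Conditions: HF·pyridine, pyridine, THF, 0 °C → rt
Reagents that add atoms: none
Why: Fluoride-mediated desilylation under buffered conditions removes the two tertiary silyl ethers without acyl migration or ester cleavage and should release the target.

**Compound list**

1 | acrolein | C=CC=O | starting material
2 | (3R,4R)-4-(methoxymethoxy)hexa-1,5-dien-3-ol | C=C[C@@H](OCOC)[C@H](O)C=C | intermediate
3 | (1S,2R)-2-(methoxymethoxy)-1-[(2R)-oxiran-2-yl]but-3-en-1-ol | C=C[C@@H](OCOC)[C@H](O)[C@H]1CO1 | intermediate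
4 | (2R)-2-(methoxymethoxy)-1-[(2R)-oxiran-2-yl]but-3-en-1-one | C=C[C@@H](OCOC)C(=O)[C@H]1CO1 | intermediate
5 | (R)-lactic acid | C[C@@H](O)C(=O)O | starting material
6 | pivalaldehyde | CC(C)(C)C=O | starting material
7 | (2R,5R)-2-tert-butyl-5-methyl-1,3-dioxolan-4-one (cis) | C[C@H]1O[C@@H](C(C)(C)C)OC1=O | intermediate
8 | lithium enolate of 7 (formed in the flask) | CC1=C([O-])O[C@H](C(C)(C)C)O1.[Li+] | intermediate
9 | lithium aldolate: C8 alkoxide bearing the dioxolanone at C17, the C6–C7 epoxide and the C9 MOM ether (formed in the flask) | [Li+].[O-][C@@]([C@H]1CO1)([C@H](OCOC)C=C)[C@]1(C)O[C@@H](C(C)(C)C)OC1=O | intermediate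
10 | lactone triol, (3S,4R,5S)-3,4-dihydroxy-5-(hydroxymethyl)-4-[(1R)-1-(methoxymethoxy)prop-2-en-1-yl]-3-methyloxolan-2-one | OC[C@@H]1OC(=O)[C@@](C)(O)[C@@]1(O)[C@H](OCOC)C=C | intermediate
11 | tris(triethylsilyl) ether of 10 (C6–O, C8–O, C17–O) | CC[Si](CC)(CC)OC[C@@H]1OC(=O)[C@@](C)(O[Si](CC)(CC)CC)[C@@]1(O[Si](CC)(CC)CC)[C@H](OCOC)C=C | intermediate
12 | C9 alcohol (11 without the MOM group) | CC[Si](CC)(CC)OC[C@@H]1OC(=O)[C@@](C)(O[Si](CC)(CC)CC)[C@@]1(O[Si](CC)(CC)CC)[C@H](O)C=C | intermediate
13 | C9 acetate of 12 | CC[Si](CC)(CC)OC[C@@H]1OC(=O)[C@@](C)(O[Si](CC)(CC)CC)[C@@]1(O[Si](CC)(CC)CC)[C@H](OC(C)=O)C=C | intermediate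
14 | methacrolein | CC(=C)C=O | starting material
15 | (E)-enal: 13 with the vinyl group replaced by (E)-CH=C(CH3)CHO (C10=C1, C2 aldehyde) | CC[Si](CC)(CC)OC[C@@H]1OC(=O)[C@@](C)(O[Si](CC)(CC)CC)[C@@]1(O[Si](CC)(CC)CC)[C@H](OC(C)=O)/C=C(\C)C=O | intermediate
16 | ethyl vinyl ketone (pent-1-en-3-one) | CCC(=O)C=C | starting material
17 | (Z)-3-(tert-butyldimethylsilyloxy)penta-1,3-diene | C=C/C(O[Si](C)(C)C(C)(C)C)=C/C | intermediate
18 | Diels–Alder adduct: cyclohexene with C12 silyl enol ether (C12=C13), 11-methyl trans to C9, C2 aldehyde on quaternary C1 | CC[Si](CC)(CC)OC[C@@H]1OC(=O)[C@@](C)(O[Si](CC)(CC)CC)[C@@]1(O[Si](CC)(CC)CC)[C@H](OC(C)=O)[C@H]2[C@H](C)C(O[Si](C)(C)C(C)(C)C)=CC[C@]2(C)C=O | intermediate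
19 | enone aldehyde (C12 ketone, C13=C14) | CC[Si](CC)(CC)OC[C@@H]1OC(=O)[C@@](C)(O[Si](CC)(CC)CC)[C@@]1(O[Si](CC)(CC)CC)[C@H](OC(C)=O)[C@H]2[C@H](C)C(=O)C=C[C@]2(C)C=O | intermediate
20 | (2R,3R) C2 alcohol with C3 MOM ether and C4 vinyl group | CC[Si](CC)(CC)OC[C@@H]1OC(=O)[C@@](C)(O[Si](CC)(CC)CC)[C@@]1(O[Si](CC)(CC)CC)[C@H](OC(C)=O)[C@H]2[C@H](C)C(=O)C=C[C@]2(C)[C@@H](O)[C@H](OCOC)C=C | intermediate
21 | C2 acetate of 20 | CC[Si](CC)(CC)OC[C@@H]1OC(=O)[C@@](C)(O[Si](CC)(CC)CC)[C@@]1(O[Si](CC)(CC)CC)[C@H](OC(C)=O)[C@H]2[C@H](C)C(=O)C=C[C@]2(C)[C@@H](OC(C)=O)[C@H](OCOC)C=C | intermediate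
22 | C12 allylic alcohol (C12 epimers) | CC[Si](CC)(CC)OC[C@@H]1OC(=O)[C@@](C)(O[Si](CC)(CC)CC)[C@@]1(O[Si](CC)(CC)CC)[C@H](OC(C)=O)[C@H]2[C@H](C)C(O)C=C[C@]2(C)[C@@H](OC(C)=O)[C@H](OCOC)C=C | intermediate
23 | cyclohexa-1,3-diene (C11=C12, C13=C14) | CC[Si](CC)(CC)OC[C@@H]1OC(=O)[C@@](C)(O[Si](CC)(CC)CC)[C@@]1(O[Si](CC)(CC)CC)[C@H](OC(C)=O)[C@H]2C(C)=CC=C[C@]2(C)[C@@H](OC(C)=O)[C@H](OCOC)C=C | intermediate
24 | (11S,12R)-11,12-diol | CC[Si](CC)(CC)OC[C@@H]1OC(=O)[C@@](C)(O[Si](CC)(CC)CC)[C@@]1(O[Si](CC)(CC)CC)[C@H](OC(C)=O)[C@H]2[C@](C)(O)[C@H](O)C=C[C@]2(C)[C@@H](OC(C)=O)[C@H](OCOC)C=C | intermediate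
25 | 11,12-acetonide of 24 | CC[Si](CC)(CC)OC[C@@H]1OC(=O)[C@@](C)(O[Si](CC)(CC)CC)[C@@]1(O[Si](CC)(CC)CC)[C@H](OC(C)=O)[C@H]2[C@]3(C)OC(C)(C)O[C@@H]3C=C[C@]2(C)[C@@H](OC(C)=O)[C@H](OCOC)C=C | intermediate
26 | vicinal diol from the vinyl group of 25 (C4 epimers; formed in the flask) | CC[Si](CC)(CC)OC[C@@H]1OC(=O)[C@@](C)(O[Si](CC)(CC)CC)[C@@]1(O[Si](CC)(CC)CC)[C@H](OC(C)=O)[C@H]2[C@]3(C)OC(C)(C)O[C@@H]3C=C[C@]2(C)[C@@H](OC(C)=O)[C@H](OCOC)C(O)CO | intermediate
27 | C4 aldehyde | CC[Si](CC)(CC)OC[C@@H]1OC(=O)[C@@](C)(O[Si](CC)(CC)CC)[C@@]1(O[Si](CC)(CC)CC)[C@H](OC(C)=O)[C@H]2[C@]3(C)OC(C)(C)O[C@@H]3C=C[C@]2(C)[C@@H](OC(C)=O)[C@H](OCOC)C=O | intermediate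
28 | (4S) C4 alcohol with C5 isopropenyl group | CC[Si](CC)(CC)OC[C@@H]1OC(=O)[C@@](C)(O[Si](CC)(CC)CC)[C@@]1(O[Si](CC)(CC)CC)[C@H](OC(C)=O)[C@H]2[C@]3(C)OC(C)(C)O[C@@H]3C=C[C@]2(C)[C@@H](OC(C)=O)[C@H](OCOC)[C@@H](O)C(C)=C | intermediate
29 | C4 hexanoate of 28 | CC[Si](CC)(CC)OC[C@@H]1OC(=O)[C@@](C)(O[Si](CC)(CC)CC)[C@@]1(O[Si](CC)(CC)CC)[C@H](OC(C)=O)[C@H]2[C@]3(C)OC(C)(C)O[C@@H]3C=C[C@]2(C)[C@@H](OC(C)=O)[C@H](OCOC)[C@@H](OC(=O)CCCCC)C(C)=C | intermediate
30 | C6 aldehyde (primary silyl ether of 29 oxidised) | O=C[C@@H]1OC(=O)[C@@](C)(O[Si](CC)(CC)CC)[C@@]1(O[Si](CC)(CC)CC)[C@H](OC(C)=O)[C@H]2[C@]3(C)OC(C)(C)O[C@@H]3C=C[C@]2(C)[C@@H](OC(C)=O)[C@H](OCOC)[C@@H](OC(=O)CCCCC)C(C)=C | intermediate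
31 | metathesis diene (C7 vinyl, C5 isopropenyl) | C=C[C@@H]1OC(=O)[C@@](C)(O[Si](CC)(CC)CC)[C@@]1(O[Si](CC)(CC)CC)[C@H](OC(C)=O)[C@H]2[C@]3(C)OC(C)(C)O[C@@H]3C=C[C@]2(C)[C@@H](OC(C)=O)[C@H](OCOC)[C@@H](OC(=O)CCCCC)C(C)=C | intermediate
32 | protected macrocycle: target with C3 MOM ether, C8 and C17 triethylsilyl ethers and 11,12-acetonide | CCCCCC(=O)O[C@H]1/C(C)=C\[C@@H]2OC(=O)[C@@](C)(O[Si](CC)(CC)CC)[C@@]2(O[Si](CC)(CC)CC)[C@H](OC(C)=O)[C@H]2[C@]3(C)OC(C)(C)O[C@@H]3C=C[C@]2(C)[C@@H](OC(C)=O)[C@@H]1OCOC | intermediate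
33 | 8,17-bis(triethylsilyl) ether of the target | CCCCCC(=O)O[C@H]1/C(C)=C\[C@@H]2OC(=O)[C@@](C)(O[Si](CC)(CC)CC)[C@@]2(O[Si](CC)(CC)CC)[C@H](OC(C)=O)[C@H]2[C@](C)(O)[C@H](O)C=C[C@]2(C)[C@@H](OC(C)=O)[C@@H]1O | intermediate
34 | CNP0153048.1 | CCCCCC(=O)O[C@H]1/C(C)=C\[C@@H]2OC(=O)[C@@](C)(O)[C@@]2(O)[C@H](OC(C)=O)[C@H]2[C@](C)(O)[C@H](O)C=C[C@]2(C)[C@@H](OC(C)=O)[C@@H]1O | target

**Count and risks**

Total: 26 steps. Longest linear sequence: 24 steps (steps 1–3, 5–9 and 11–26, from acrolein).

Step 5 (key step). What may go wrong: proton transfer from the acidic C9–H of the ketone to the enolate instead of addition; loss of facial selectivity at C8 if lithium binds the epoxide oxygen and not the MOM ether; migration of the epoxide to C7–C8 by the C8 alkoxide, or capture of the activated epoxide by solvent, before the acylal oxygen closes the ring. The fallback sets out from 4 and 7 and makes the two bonds in separate, known operations. The aldol addition is quenched with acid at −78 °C and the aldol adduct F1 is isolated. LiOH in THF/water at 0 °C cleaves the acylal ester to the epoxy dihydroxy acid F2 and frees pivalaldehyde. Camphorsulfonic acid in CH2Cl2 then closes the γ-lactone by the classical 5-exo opening of a γ,δ-epoxy acid, which comes back to the route at 10.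

Step 24. What may go wrong: slow initiation at the 1,1-disubstituted alkene next to the acyloxy group, intermolecular metathesis to dimers, or closure to the E ring alkene. The fallback sets out from 25 and closes the ring at C4–C5 by a Nozaki–Hiyama–Kishi reaction. Swern oxidation of the primary silyl ether gives the C6 aldehyde F3. Stork–Zhao olefination (ylide from (1-iodoethyl)triphenylphosphonium iodide, NaN(SiMe3)2, −78 °C) gives the (Z)-vinyl iodide F4. OsO4/NaIO4 cleaves the terminal vinyl group to the C4 aldehyde F5. CrCl2 with catalytic NiCl2 in DMSO under high dilution should give the macrocyclic allylic alcohol F6, expected as the Felkin (3,4-anti) epimer. Mitsunobu esterification with hexanoic acid (PPh3, DIAD) then inverts C4 and comes back to the route at 32; should the cyclisation give the 4S alcohol instead, plain acylation with hexanoyl chloride gives 32.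

Step 11. What may go wrong: slow bond formation at the hindered β-carbon with decomposition of the silyl enol ether, a stepwise Mukaiyama–Michael path that erodes the trans relationship at C1/C10, or poor facial selectivity. The fallback sets out from 15 and replaces Lewis-acid activation of the enal by a more reactive 1-amino-3-siloxy diene under thermal, concerted conditions. Purchased 4-(dimethylamino)but-3-en-2-one is methylated at its methyl group (LiN(iPr)2, MeI) to the ethyl ketone F7. KN(SiMe3)2 and t-BuMe2SiCl convert F7 into the aminosiloxy diene F8. Heating F8 with 15 in toluene should give the cycloadduct F9. Acetyl chloride at −78 °C then eliminates the amine and cleaves the silyl enol ether, which comes back to the route at 19 and makes step 12 unnecessary.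

**Further compounds**

F1 | step 5 | aldol adduct (C8 tertiary alcohol with intact dioxolanone and epoxide) | O[C@@]([C@H]1CO1)([C@H](OCOC)C=C)[C@]1(C)O[C@@H](C(C)(C)C)OC1=O
F2 | step 5 | epoxy dihydroxy acid (C17 acid, C8 and C17 hydroxyls, C6–C7 epoxide) | O[C@@]([C@H]1CO1)([C@H](OCOC)C=C)[C@](C)(O)C(=O)O
F3 | step 24 | C6 aldehyde of 25 | O=C[C@@H]1OC(=O)[C@@](C)(O[Si](CC)(CC)CC)[C@@]1(O[Si](CC)(CC)CC)[C@H](OC(C)=O)[C@H]2[C@]3(C)OC(C)(C)O[C@@H]3C=C[C@]2(C)[C@@H](OC(C)=O)[C@H](OCOC)C=C
F4 | step 24 | (Z)-vinyl iodide (C5 iodide, C5=C6) | I/C(C)=C\[C@@H]1OC(=O)[C@@](C)(O[Si](CC)(CC)CC)[C@@]1(O[Si](CC)(CC)CC)[C@H](OC(C)=O)[C@H]2[C@]3(C)OC(C)(C)O[C@@H]3C=C[C@]2(C)[C@@H](OC(C)=O)[C@H](OCOC)C=C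
F5 | step 24 | vinyl iodide C4 aldehyde | I/C(C)=C\[C@@H]1OC(=O)[C@@](C)(O[Si](CC)(CC)CC)[C@@]1(O[Si](CC)(CC)CC)[C@H](OC(C)=O)[C@H]2[C@]3(C)OC(C)(C)O[C@@H]3C=C[C@]2(C)[C@@H](OC(C)=O)[C@H](OCOC)C=O
F6 | step 24 | macrocyclic C4 alcohol (4-epimer of the target configuration) | O[C@@H]1/C(C)=C\[C@@H]2OC(=O)[C@@](C)(O[Si](CC)(CC)CC)[C@@]2(O[Si](CC)(CC)CC)[C@H](OC(C)=O)[C@H]2[C@]3(C)OC(C)(C)O[C@@H]3C=C[C@]2(C)[C@@H](OC(C)=O)[C@@H]1OCOC
F7 | step 11 | (E)-1-(dimethylamino)pent-1-en-3-one | CCC(=O)/C=C/N(C)C
F8 | step 11 | (1E,3Z)-3-(tert-butyldimethylsilyloxy)-N,N-dimethylpenta-1,3-dien-1-amine | C/C=C(/C=C/N(C)C)O[Si](C)(C)C(C)(C)C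
F9 | step 11 | cycloadduct with C14 dimethylamino group and C12 silyl enol ether (C14 epimers) | CC[Si](CC)(CC)OC[C@@H]1OC(=O)[C@@](C)(O[Si](CC)(CC)CC)[C@@]1(O[Si](CC)(CC)CC)[C@H](OC(C)=O)[C@H]2[C@H](C)C(O[Si](C)(C)C(C)(C)C)=CC(N(C)C)[C@]2(C)C=O
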